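**Retrosynthetic overview**
1. Daucane numbering is used throughout. C1 is the quaternary carbon (it bears methyl C15). C2 and C3 are the CH2 groups of five-membered ring A. C4 is the isopropyl-bearing sp2 carbon and C5 the sp2 fusion carbon. C6 to C10 complete seven-membered ring B, where C8 bears C14 and C9 is the =CH.
2. The last bond is the C14–O ester, made by Mitsunobu coupling of vanillic acid with dauca-4,8-dien-14-ol. The alcohol comes from a C8 enoate whose ring A still holds a C3 ketone, which is removed by 1,2-reduction and ionic hydrogenation.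
3. Ring B comes from one-carbon ring expansion of a six-membered C9 ketone with ethyl diazoacetate, which inserts C8 and brings C14. Hydrogenolysis of the enol triflate then places the C8=C9 double bond.
4. Ring A: the C1–C2 and C3–C4 bonds form in one flask from an allyl ethynyl ether, by a [3,3] shift followed by closure of the resulting allylketene. The C2 unit comes from trichloroethylene and is tethered through oxygen to C4. The enabling feature is that quaternary C1 is allylic to the tetrasubstituted C4=C5 double bond. C1–C5–C4 is therefore an allyl triad, and its transposed form has a flat C1=C5 ring alkene and a secondary C4 carbinol. That carbinol is easy to set (CBS reduction) and relays its chirality to C1.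
5. Ring order: the six-membered ring is bought with Hagemann's ester, ring A is built next, and the six-membered ring is then expanded to ring B.

Key step: step 6

Assumption: commercial racemic Hagemann's ester is used (its stereocentre is erased in step 1). The stereocentres at C8 of 15, at C3 of 18 and at C9 of F5 are destroyed later, so they are left undefined in names and SMILES.

Step 1
Reactants: 1 Hagemann's ester (ethyl 2-methyl-4-oxocyclohex-2-ene-1-carboxylate)
Product: 2 ethyl 7-methyl-1,4-dioxaspiro[4.5]dec-7-ene-8-carboxylate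
Conditions: HOCH2CH2OH, p-TsOH·H2O (cat.), toluene, reflux, Dean–Stark trap
Reagents that add atoms: ethylene glycol, OCCO
Why: Deconjugative acid-catalysed ketalisation of an enone moves the double bond to the β,γ-position of the masked ketone, which here is the tetrasubstituted C1=C5 position conjugated with the ester.

Step 2
Reactants: 2 ethyl 7-methyl-1,4-dioxaspiro[4.5]dec-7-ene-8-carboxylate
Product: 3 N-methoxy-N,7-dimethyl-1,4-dioxaspiro[4.5]dec-7-ene-8-carboxamide
Conditions: MeNH(OMe)·HCl, AlMe3, CH2Cl2, 0 °C to reflux
Reagents that add atoms: N,O-dimethylhydroxylamine hydrochloride, CNOC.Cl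
Why: Weinreb amide synthesis by aluminium amide aminolysis of an ester is non-basic, so the enoate is not deprotonated at its γ-positions and the ketal should survive.

Step 3
Reactants: 3 N-methoxy-N,7-dimethyl-1,4-dioxaspiro[4.5]dec-7-ene-8-carboxamide; 4 isopropylmagnesium chloride
Product: 5 2-methyl-1-(7-methyl-1,4-dioxaspiro[4.5]dec-7-en-8-yl)propan-1-one
Conditions: THF, 0 °C to rt; aq. NH4Cl
Reagents that add atoms: none
Why: In the Weinreb ketone synthesis the chelated tetrahedral adduct stops over-addition, and the fully substituted β-carbon blocks conjugate addition.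

Step 4
Reactants: 5 2-methyl-1-(7-methyl-1,4-dioxaspiro[4.5]dec-7-en-8-yl)propan-1-one
Product: 6 (1S)-2-methyl-1-(7-methyl-1,4-dioxaspiro[4.5]dec-7-en-8-yl)propan-1-ol
Conditions: 2-methyl-CBS-oxazaborolidine, i.e. 1-methyl-3,3-diphenyltetrahydro-1H,3H-pyrrolo[1,2-c][1,3,2]oxazaborole (20 mol %, enantiomer chosen for the configuration of 6), BH3·SMe2, toluene, −40 to −20 °C; MeOH
Reagents that add atoms: none
Why: In the Corey–Bakshi–Shibata reduction the twisted 2-methylcyclohexenyl group should act as the large substituent, so one enantiomer of the catalyst should give the (S)-carbinol at C4, and the tetrasubstituted alkene resists hydroboration.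

Step 5
Reactants: 6 (1S)-2-methyl-1-(7-methyl-1,4-dioxaspiro[4.5]dec-7-en-8-yl)propan-1-ol; 7 trichloroethylene
Product: 8 8-[(1S)-1-{[(E)-1,2-dichloroethenyl]oxy}-2-methylpropyl]-7-methyl-1,4-dioxaspiro[4.5]dec-7-ene
Conditions: KH, THF, 0 °C; then 7, −50 °C to rt
Reagents that add atoms: none
Why: This is the standard dichlorovinyl ether synthesis, in which the alkoxide adds anti to dichloroacetylene made in the flask from trichloroethylene, giving the (E)-ether without touching the carbinol stereocentre.

Step 6
Reactants: 8 8-[(1S)-1-{[(E)-1,2-dichloroethenyl]oxy}-2-methylpropyl]-7-methyl-1,4-dioxaspiro[4.5]dec-7-ene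
Product: 13 (7aS)-7a-methyl-3-(propan-2-yl)-4,5,7,7a-tetrahydro-1H-indene-2,6-dione, via lithium alkoxyacetylide 9 (not isolated), via allyl ethynyl ether 10 (not isolated), via allylketene 11 (not isolated), via ketal enone 12 (not isolated)
Conditions: n-BuLi (2.2 equiv), THF, −78 °C; 2,6-lutidinium triflate (1.3 equiv), −78 °C to rt, then 60 °C (0.01 M); 1 M HCl, rt
Reagents that add atoms: water, O; n-butyllithium, [Li]CCCC (its lithium stands only in 9)
Why: Proposed new method: two equivalents of n-BuLi turn 8 by dehydrochlorination and Cl/Li exchange into acetylide 9, and protonation by the non-nucleophilic lutidinium salt frees allyl ethynyl ether 10, which undergoes the [3,3]-sigmatropic shift known for allyl alkynyl ethers at or below room temperature and so joins the terminal alkyne carbon (C2) to the methyl-bearing ring carbon (C1) to give allylketene 11. In 11 the CH terminus (C4) of the new (E)-isobutylidene group attacks the ketene carbonyl carbon (C3) in the ketene plane, a tertiary cation at C5 paired with an enolate develops, and loss of the C4 proton gives the conjugated cyclopentenone 12, which aqueous HCl deketalises to 13; this ketene–alkene closure of a plain trisubstituted alkene is the part without direct precedent. The closest known reaction types are the [3,3]/5-exo-dig sequence of benzyl alkynyl ethers to 2-indanones, the thermal carbocyclisation of allyl ketenimines made by aza-Claisen shift of N-allyl ynamides, and the acylium cyclisation of 4-alkenoic acids to 2-cyclopentenones. Ring A closes 5-exo-dig at the ketene and 5-endo-trig at the alkene, which cationic closures to a tertiary centre tolerate, while the usual ketene [2+2] outlet is shut because it would demand a bicyclo[2.1.0]pentanone. The only new stereocentre, quaternary C1, is fixed by suprafacial 1,3-chirality transfer from the (S)-carbinol: A(1,3) strain against the cis ring methyl holds the carbinol hydrogen inside and the isopropyl group outside, so the ether oxygen and hence C2 sit on one face only, whether the transition state is chair or boat. The step needs the shift to outrun retro-ene loss of the ether and the closure to outrun ketene dimerisation or capture, which the low barrier of ynol ether shifts, the three-atom distance between ketene and alkene, high dilution and the absence of nucleophiles should secure.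

Step 7
Reactants: 13 (7aS)-7a-methyl-3-(propan-2-yl)-4,5,7,7a-tetrahydro-1H-indene-2,6-dione; 14 ethyl diazoacetate
Product: 15 ethyl (8aS)-8a-methyl-2,7-dioxo-3-(propan-2-yl)-1,2,4,5,6,7,8,8a-octahydroazulene-6-carboxylate
Conditions: BF3·OEt2, Et2O, 0 °C to rt
Reagents that add atoms: none
Why: In the Büchner–Curtius–Schlotterbeck homologation the diazo ester adds to the BF3-activated saturated C9 ketone, the unhindered C7 methylene should migrate rather than the neopentyl C10 methylene next to C1, and the hindered tetrasubstituted enone should stay inert.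

Step 8
Reactants: 15 ethyl (8aS)-8a-methyl-2,7-dioxo-3-(propan-2-yl)-1,2,4,5,6,7,8,8a-octahydroazulene-6-carboxylate
Product: 16 ethyl (8aS)-8a-methyl-2-oxo-3-(propan-2-yl)-7-(trifluoromethylsulfonyloxy)-1,2,4,5,8,8a-hexahydroazulene-6-carboxylate
Conditions: NaH (1.05 equiv), THF, 0 °C; PhNTf2, 0 °C to rt; aq. NH4Cl
Reagents that add atoms: N-phenylbis(trifluoromethanesulfonimide), O=S(=O)(N(c1ccccc1)S(=O)(=O)C(F)(F)F)C(F)(F)F
Why: This is O-sulfonylation of a β-keto ester enolate, where one equivalent of base removes only the most acidic proton and the enol triflate fixes the double bond at C8=C9.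

Step 9
Reactants: 16 ethyl (8aS)-8a-methyl-2-oxo-3-(propan-2-yl)-7-(trifluoromethylsulfonyloxy)-1,2,4,5,8,8a-hexahydroazulene-6-carboxylate
Product: 17 ethyl (8aS)-8a-methyl-2-oxo-3-(propan-2-yl)-1,2,4,5,8,8a-hexahydroazulene-6-carboxylate
Conditions: Pd(OAc)2 (5 mol %), PPh3 (10 mol %), HCO2H, n-Bu3N, DMF, 60 °C
Reagents that add atoms: none
Why: In this palladium-catalysed formate hydrogenolysis of an enol triflate, zerovalent palladium inserts into the C–O bond and formate delivers hydride, while the tetrasubstituted enone is too hindered for conjugate reduction.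

Step 10
Reactants: 17 ethyl (8aS)-8a-methyl-2-oxo-3-(propan-2-yl)-1,2,4,5,8,8a-hexahydroazulene-6-carboxylate
Product: 18 ethyl (8aS)-2-hydroxy-8a-methyl-3-(propan-2-yl)-1,2,4,5,8,8a-hexahydroazulene-6-carboxylate
Conditions: NaBH4, CeCl3·7H2O, MeOH, −20 to 0 °C
Reagents that add atoms: none
Why: The Luche reduction gives 1,2-reduction of the enone and leaves the enoate alone, and the configuration of the new carbinol does not matter because it is lost in step 11.

Step 11
Reactants: 18 ethyl (8aS)-2-hydroxy-8a-methyl-3-(propan-2-yl)-1,2,4,5,8,8a-hexahydroazulene-6-carboxylate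
Product: 19 ethyl (8aR)-8a-methyl-3-(propan-2-yl)-1,2,4,5,8,8a-hexahydroazulene-6-carboxylate
Conditions: Et3SiH (3 equiv), BF3·OEt2, CH2Cl2, −78 to −20 °C
Reagents that add atoms: none
Why: In this ionic hydrogenation (Kursanov–Parnes type) of an allylic alcohol, the C3–C4–C5 allyl cation should take hydride at the open secondary C3 rather than at C5 beside quaternary C1, which keeps the C4=C5 alkene, and the electron-poor enoate is not protonated.

Step 12
Reactants: 19 ethyl (8aR)-8a-methyl-3-(propan-2-yl)-1,2,4,5,8,8a-hexahydroazulene-6-carboxylate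
Product: 20 [(8aR)-8a-methyl-3-(propan-2-yl)-1,2,4,5,8,8a-hexahydroazulen-6-yl]methanol (dauca-4,8-dien-14-ol)
Conditions: i-Bu2AlH (2.5 equiv), CH2Cl2, −78 to 0 °C; aq. Rochelle salt
Reagents that add atoms: none
Why: i-Bu2AlH reduces an α,β-unsaturated ester cleanly by 1,2-addition to the allylic alcohol.

Step 13
Reactants: 20 [(8aR)-8a-methyl-3-(propan-2-yl)-1,2,4,5,8,8a-hexahydroazulen-6-yl]methanol; 21 vanillic acid (4-hydroxy-3-methoxybenzoic acid)
Product: 22 [(8aR)-8a-methyl-3-(propan-2-yl)-1,2,4,5,8,8a-hexahydroazulen-6-yl]methyl 4-hydroxy-3-methoxybenzoate (target)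
Conditions: PPh3, DIAD, THF, 0 °C to rt
Reagents that add atoms: none
Why: In the Mitsunobu esterification the carboxylic acid is far more acidic than the phenol and is the only pronucleophile engaged, so no phenol protection is needed, and the primary allylic oxyphosphonium ion should be displaced directly.

**Compound list**
1 | Hagemann's ester, ethyl 2-methyl-4-oxocyclohex-2-ene-1-carboxylate (racemic) | CCOC(=O)C1CCC(=O)C=C1C | starting material
2 | ethyl 7-methyl-1,4-dioxaspiro[4.5]dec-7-ene-8-carboxylate | CCOC(=O)C1=C(C)CC2(CC1)OCCO2 | intermediate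
3 | N-methoxy-N,7-dimethyl-1,4-dioxaspiro[4.5]dec-7-ene-8-carboxamide | CON(C)C(=O)C1=C(C)CC2(CC1)OCCO2 | intermediate
4 | isopropylmagnesium chloride | CC(C)[Mg]Cl | starting material
5 | 2-methyl-1-(7-methyl-1,4-dioxaspiro[4.5]dec-7-en-8-yl)propan-1-one | CC(C)C(=O)C1=C(C)CC2(CC1)OCCO2 | intermediate
6 | (1S)-2-methyl-1-(7-methyl-1,4-dioxaspiro[4.5]dec-7-en-8-yl)propan-1-ol | CC(C)[C@H](O)C1=C(C)CC2(CC1)OCCO2 | intermediate
7 | trichloroethylene | ClC=C(Cl)Cl | starting material
8 | 8-[(1S)-1-{[(E)-1,2-dichloroethenyl]oxy}-2-methylpropyl]-7-methyl-1,4-dioxaspiro[4.5]dec-7-ene | CC(C)[C@H](O/C(Cl)=C\Cl)C1=C(C)CC2(CC1)OCCO2 | intermediate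
9 | lithium acetylide of 10 (lithium alkoxyacetylide) | CC(C)[C@H](OC#C[Li])C1=C(C)CC2(CC1)OCCO2 | intermediate
10 | 8-[(1S)-1-(ethynyloxy)-2-methylpropyl]-7-methyl-1,4-dioxaspiro[4.5]dec-7-ene | CC(C)[C@H](OC#C)C1=C(C)CC2(CC1)OCCO2 | intermediate
11 | 2-[(7S,8E)-7-methyl-8-(2-methylpropylidene)-1,4-dioxaspiro[4.5]decan-7-yl]ethen-1-one (allylketene) | CC(C)/C=C1\CCC2(OCCO2)C[C@@]1(C)C=C=O | intermediate
12 | 6,6-ethylene ketal of 13, (7aR) by CIP with the same spatial arrangement as 13 | CC(C)C1=C2CCC3(OCCO3)C[C@@]2(C)CC1=O | intermediate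
13 | (7aS)-7a-methyl-3-(propan-2-yl)-4,5,7,7a-tetrahydro-1H-indene-2,6-dione | CC(C)C1=C2CCC(=O)C[C@@]2(C)CC1=O | intermediate
14 | ethyl diazoacetate | CCOC(=O)C=[N+]=[N-] | starting material
15 | ethyl (8aS)-8a-methyl-2,7-dioxo-3-(propan-2-yl)-1,2,4,5,6,7,8,8a-octahydroazulene-6-carboxylate | CC(C)C1=C2CCC(C(=O)OCC)C(=O)C[C@@]2(C)CC1=O | intermediate
16 | ethyl (8aS)-8a-methyl-2-oxo-3-(propan-2-yl)-7-(trifluoromethylsulfonyloxy)-1,2,4,5,8,8a-hexahydroazulene-6-carboxylate | CC(C)C1=C2CCC(C(=O)OCC)=C(OS(=O)(=O)C(F)(F)F)C[C@@]2(C)CC1=O | intermediate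
17 | ethyl (8aS)-8a-methyl-2-oxo-3-(propan-2-yl)-1,2,4,5,8,8a-hexahydroazulene-6-carboxylate | CC(C)C1=C2CCC(C(=O)OCC)=CC[C@@]2(C)CC1=O | intermediate
18 | ethyl (8aS)-2-hydroxy-8a-methyl-3-(propan-2-yl)-1,2,4,5,8,8a-hexahydroazulene-6-carboxylate | CC(C)C1=C2CCC(C(=O)OCC)=CC[C@@]2(C)CC1O | intermediate
19 | ethyl (8aR)-8a-methyl-3-(propan-2-yl)-1,2,4,5,8,8a-hexahydroazulene-6-carboxylate | CC(C)C1=C2CCC(C(=O)OCC)=CC[C@@]2(C)CC1 | intermediate
20 | [(8aR)-8a-methyl-3-(propan-2-yl)-1,2,4,5,8,8a-hexahydroazulen-6-yl]methanol | CC(C)C1=C2CCC(CO)=CC[C@@]2(C)CC1 | intermediate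
21 | vanillic acid | COc1cc(C(=O)O)ccc1O | starting material
22 | [(8aR)-8a-methyl-3-(propan-2-yl)-1,2,4,5,8,8a-hexahydroazulen-6-yl]methyl 4-hydroxy-3-methoxybenzoate | COc1cc(C(=O)OCC2=CC[C@@]3(C)CCC(C(C)C)=C3CC2)ccc1O | target

**Step count**
Total step count: 13. Longest linear sequence: 13 steps (1 to 22).

**Steps most likely to fail**

Step 6 (key step).
- The ketene may dimerise or be captured by adventitious nucleophiles faster than ring A closes.
- n-BuLi may trigger a Wittig-type rearrangement of the allylic ether.
- The sigmatropic shift at the crowded tetrasubstituted alkene may lag behind retro-ene loss of the ether.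
- The fallback uses known chemistry, sets out from 6 and comes back at 13. Acetylation (Ac2O, DMAP, pyridine) gives the (1S)-acetate F1. LDA and Me3SiCl in THF at −78 °C give the silyl ketene acetal F2, which on warming undergoes the Ireland–Claisen rearrangement with the same A(1,3)-controlled chirality transfer to the trimethylsilyl ester F3. Aqueous work-up gives the 4-alkenoic acid F4. P2O5 in MeSO3H (Eaton's reagent) then cyclises it through the acylium ion to the cyclopentenone, and the aqueous work-up also removes the ketal.

Step 7.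
- Migratory selectivity between the C7 and C10 methylene groups may be poor, or the diazo ester may attack at the enone carbonyl.
- The fallback sets out from 13 and comes back at 15. Ethyl diazoacetate 14 is lithiated with LDA in THF at −78 °C and added as a carbon nucleophile to the more reactive saturated ketone, giving the α-diazo-β-hydroxy ester F5. Rh2(OAc)4 (1 mol %) in CH2Cl2 then releases nitrogen, and the rhodium carbenoid undergoes a 1,2-alkyl shift. Addition and migration thus become separate events, each open to its own control.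

Step 4.
- Facial discrimination may be low because both ketone substituents are branched.
- The fallback sets out from 2 and comes back at 6. i-Bu2AlH reduces the ester to the allylic alcohol F6, and MnO2 oxidises it to the enal F7. Catalytic asymmetric alkylation with i-Pr2Zn and (2S)-(−)-3-exo-morpholinoisoborneol should then build the (S)-carbinol by C–C bond formation, where the aldehyde offers hydrogen against alkenyl as a far larger size difference.

**Further compounds**
F1 | step 6 | (1S)-2-methyl-1-(7-methyl-1,4-dioxaspiro[4.5]dec-7-en-8-yl)propyl acetate | CC(C)[C@H](OC(C)=O)C1=C(C)CC2(CC1)OCCO2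
F2 | step 6 | 7-methyl-8-[(1S)-2-methyl-1-{[1-(trimethylsilyloxy)ethenyl]oxy}propyl]-1,4-dioxaspiro[4.5]dec-7-ene | CC(C)[C@H](OC(=C)O[Si](C)(C)C)C1=C(C)CC2(CC1)OCCO2
F3 | step 6 | trimethylsilyl 2-[(7S,8E)-7-methyl-8-(2-methylpropylidene)-1,4-dioxaspiro[4.5]decan-7-yl]acetate | CC(C)/C=C1\CCC2(OCCO2)C[C@@]1(C)CC(=O)O[Si](C)(C)C
F4 | step 6 | 2-[(7S,8E)-7-methyl-8-(2-methylpropylidene)-1,4-dioxaspiro[4.5]decan-7-yl]acetic acid | CC(C)/C=C1\CCC2(OCCO2)C[C@@]1(C)CC(=O)O
F5 | step 7 | ethyl 2-diazo-2-[(7aS)-6-hydroxy-7a-methyl-2-oxo-3-(propan-2-yl)-2,4,5,6,7,7a-hexahydro-1H-inden-6-yl]acetate | CC(C)C1=C2CCC(O)(C(=[N+]=[N-])C(=O)OCC)C[C@@]2(C)CC1=O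
F6 | step 4 | (7-methyl-1,4-dioxaspiro[4.5]dec-7-en-8-yl)methanol | OCC1=C(C)CC2(CC1)OCCO2
F7 | step 4 | 7-methyl-1,4-dioxaspiro[4.5]dec-7-ene-8-carbaldehyde | O=CC1=C(C)CC2(CC1)OCCO2
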